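**Retrosynthetic overview**

1. The target is a biflavone ether. Unit 1 (5,7-dihydroxy-4'-methoxyflavone) carries on C8 an aryl ether oxygen that is the para (C4') oxygen of ring B of unit 2 (5-hydroxy-7-methoxyflavone). The strategy rests on one feature: pyranone ring C1 of unit 1 must close onto the oxygen on C8a, next to the C8 aryl ether, and not onto the C5 oxygen, which would give the 6-aryloxy isomer. Iodine on C4a of a phenol whose C8a hydroxyl alone is free (C5 and C7 as benzyl ethers) enforces this.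
2. Backwards: benzyl ether cleavage; ring C2 of unit 2 from a 2'-hydroxychalcone (I2–DMSO), itself from an aryl aldehyde and 2,6-dihydroxy-4-methoxyacetophenone; ring C1 by three-component carbonylative annulation of the 2-iodophenol, CO (becomes C4) and 4-ethynylanisole (bonds C4a–C4, C4–C3, O1–C2).
3. The iodophenol comes from SNAr of a Baeyer–Villiger-derived phenol on 4-fluorobenzaldehyde; the iodine is set earlier, ortho to the chelated hydroxyl of 2,4-bis(benzyloxy)-6-hydroxybenzaldehyde.
4. Ring order: the four benzene rings are bought; ring C1 forms in step 7 and ring C2 in step 9.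

Key step: step 7

Remark: the target has no stereocentre; flavone numbering is used for both halves, and the only stereo-elements on the way are the E alkenes of 13 and 16.

**Route**

Step 1
Reactants: 1 2,4,6-trihydroxybenzaldehyde
Product: 2 2,4-bis(benzyloxy)-6-hydroxybenzaldehyde
Conditions: BnBr (2.1 equiv), K2CO3 (2.2 equiv), DMF, 0 °C to rt
Reagents that add atoms: benzyl bromide, BrCc1ccccc1
Why: Williamson O-benzylation takes the 4-hydroxyl and one ortho hydroxyl, while the last hydroxyl, held in a hydrogen bond to the aldehyde, stays free when the bromide is limited to two equivalents.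

Step 2
Reactants: 2 2,4-bis(benzyloxy)-6-hydroxybenzaldehyde
Product: 3 4,6-bis(benzyloxy)-2-hydroxy-3-iodobenzaldehyde
Conditions: BnMe3N ICl2 (1.05 equiv), NaHCO3, CH2Cl2–MeOH, rt
Reagents that add atoms: benzyltrimethylammonium dichloroiodate, C[N+](C)(C)Cc1ccccc1.Cl[I-]Cl
Why: Electrophilic aromatic iodination should go to the carbon ortho to the chelated hydroxyl rather than to the more crowded carbon between the two benzyloxy groups, the preference known for 2-hydroxy-4,6-dialkoxyaryl ketones, and one equivalent of buffered reagent limits it to mono-iodination.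

Step 3
Reactants: 3 4,6-bis(benzyloxy)-2-hydroxy-3-iodobenzaldehyde
Product: 4 4,6-bis(benzyloxy)-3-iodo-2-(methoxymethoxy)benzaldehyde
Conditions: NaH (1.2 equiv), MOMCl (1.3 equiv), DMF, 0 °C to rt
Reagents that add atoms: chloromethyl methyl ether, COCCl
Why: Williamson-type O-alkylation of the sodium phenoxide gives the methoxymethyl ether, which masks the future C8a oxygen so that only the oxygen made in step 4 is free for ether formation.

Step 4
Reactants: 4 4,6-bis(benzyloxy)-3-iodo-2-(methoxymethoxy)benzaldehyde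
Product: 6 4,6-bis(benzyloxy)-3-iodo-2-(methoxymethoxy)phenol, via aryl formate 5 (not isolated)
Conditions: mCPBA (1.3 equiv), CH2Cl2, 0 °C to rt; then K2CO3 (cat.), MeOH, 0 °C
Reagents that add atoms: 3-chloroperoxybenzoic acid, OOC(=O)c1cccc(Cl)c1
Why: Baeyer–Villiger (Dakin-type) oxidation, in which the electron-rich tri-oxygenated aryl group migrates in the Criegee adduct to give the formate, which mild methanolysis cleaves without touching the MOM ether, the benzyl ethers or the aryl iodide.

Step 5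
Reactants: 6 4,6-bis(benzyloxy)-3-iodo-2-(methoxymethoxy)phenol; 7 4-fluorobenzaldehyde
Product: 8 4-[4,6-bis(benzyloxy)-3-iodo-2-(methoxymethoxy)phenoxy]benzaldehyde
Conditions: K2CO3 (2 equiv), DMF, 100 °C, argon
Reagents that add atoms: none
Why: SNAr (addition–elimination through a Meisenheimer complex) of the potassium phenoxide on the fluoride activated by the para formyl group; the aryl iodide on the electron-rich ring is inert in the absence of a copper or palladium catalyst.

Step 6
Reactants: 8 4-[4,6-bis(benzyloxy)-3-iodo-2-(methoxymethoxy)phenoxy]benzaldehyde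
Product: 9 4-[4,6-bis(benzyloxy)-2-hydroxy-3-iodophenoxy]benzaldehyde
Conditions: 2 M aq. HCl, THF, 45 °C
Reagents that add atoms: none
Why: Acid-catalysed hydrolysis of the methoxymethyl acetal frees the C8a hydroxyl, while the benzyl ethers, the diaryl ether, the aldehyde and the aryl iodide should tolerate dilute acid at moderate temperature.

Step 7
Reactants: 9 4-[4,6-bis(benzyloxy)-2-hydroxy-3-iodophenoxy]benzaldehyde; 10 4-ethynylanisole; 11 carbon monoxide
Product: 14 4-{[5,7-bis(benzyloxy)-2-(4-methoxyphenyl)-4-oxo-4H-chromen-8-yl]oxy}benzaldehyde, via 2-hydroxyaryl ynone 12 (not isolated), via diethylamino enone 13 (not isolated)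
Conditions: PdCl2(PPh3)2 (5 mol%), 10 (1.5 equiv), CO (20 bar), Et2NH, 120 °C, autoclave; aqueous acidic work-up
Reagents that add atoms: none
Why: PdCl2(PPh3)2 is reduced in the flask to zerovalent palladium, which adds oxidatively to the C4a–I bond of 9; CO inserts to give an aroyl divalent palladium species, which is alkynylated by the amine-activated alkyne 10 and reductively eliminates ynone 12 (bonds C4a–C4 and C4–C3). Et2NH then adds in conjugate fashion to give enaminone 13, and the C8a hydroxyl displaces the amine at C2 by addition–elimination (bond O1–C2). The closest known reaction type is the palladium-catalysed carbonylative annulation of 2-iodophenols with terminal arylalkynes in a secondary amine to give flavones. Ring C1 closes in a 6-endo sense with respect to the ynone, realised as oxa-Michael addition–elimination on 13, and no stereocentre is formed. The step needs CO insertion before alkynylation (helped by CO pressure, the absence of a copper co-catalyst and the electron-rich, di-ortho-substituted arylpalladium), pyranone over aurone closure (secured by the amine pathway), and closure through the C8a oxygen only, which is secured because iodine sits on C4a and the C5 and C7 oxygens are benzyl ethers. The aldehyde is a spectator that at most forms a reversible hemiaminal with Et2NH, returned on acidic work-up.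

Step 8
Reactants: 14 4-{[5,7-bis(benzyloxy)-2-(4-methoxyphenyl)-4-oxo-4H-chromen-8-yl]oxy}benzaldehyde; 15 1-(2,6-dihydroxy-4-methoxyphenyl)ethanone
Product: 16 5,7-bis(benzyloxy)-8-{4-[(1E)-3-(2,6-dihydroxy-4-methoxyphenyl)-3-oxoprop-1-en-1-yl]phenoxy}-2-(4-methoxyphenyl)-4H-chromen-4-one
Conditions: KOH (50% aq., excess), EtOH–THF, 0 °C to rt; then 1 M HCl to pH 4
Reagents that add atoms: none
Why: Claisen–Schmidt (crossed aldol) condensation, in which the aldehyde of 14 cannot enolise, the methyl ketone of 15 is the only enolisable partner, and E1cB dehydration gives the conjugated E alkene as the thermodynamic isomer.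

Step 9
Reactants: 16 5,7-bis(benzyloxy)-8-{4-[(1E)-3-(2,6-dihydroxy-4-methoxyphenyl)-3-oxoprop-1-en-1-yl]phenoxy}-2-(4-methoxyphenyl)-4H-chromen-4-one
Product: 17 5,7-bis(benzyloxy)-8-[4-(5-hydroxy-7-methoxy-4-oxo-4H-chromen-2-yl)phenoxy]-2-(4-methoxyphenyl)-4H-chromen-4-one
Conditions: I2 (10 mol%), DMSO, 120 °C
Reagents that add atoms: none
Why: Iodine-catalysed oxidative cyclisation of a 2'-hydroxychalcone in DMSO: oxa-Michael closure through either of the two equivalent hydroxyls, then iodination–elimination with DMSO reoxidising HI to I2, closes ring C2 and leaves the second hydroxyl as the chelated 5-OH of unit 2.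

Step 10
Reactants: 17 5,7-bis(benzyloxy)-8-[4-(5-hydroxy-7-methoxy-4-oxo-4H-chromen-2-yl)phenoxy]-2-(4-methoxyphenyl)-4H-chromen-4-one
Product: 18 5,7-dihydroxy-8-[4-(5-hydroxy-7-methoxy-4-oxo-4H-chromen-2-yl)phenoxy]-2-(4-methoxyphenyl)-4H-chromen-4-one
Conditions: BCl3 (1 M in CH2Cl2, 6 equiv), pentamethylbenzene (6 equiv), CH2Cl2, −78 to −20 °C; then MeOH–H2O
Reagents that add atoms: none
Why: Lewis-acid debenzylation, in which BCl3 cleaves the two aryl benzyl ethers at low temperature and pentamethylbenzene traps the benzyl cation so that the electron-rich rings are not C-benzylated, while the two aryl methyl ethers (neither peri to a carbonyl) and the diaryl ether should stay intact.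

**Compound list**

1 | 2,4,6-trihydroxybenzaldehyde | O=Cc1c(O)cc(O)cc1O | starting material
2 | 2,4-bis(benzyloxy)-6-hydroxybenzaldehyde | O=Cc1c(O)cc(OCc2ccccc2)cc1OCc1ccccc1 | intermediate
3 | 4,6-bis(benzyloxy)-2-hydroxy-3-iodobenzaldehyde | O=Cc1c(O)c(I)c(OCc2ccccc2)cc1OCc1ccccc1 | intermediate
4 | 4,6-bis(benzyloxy)-3-iodo-2-(methoxymethoxy)benzaldehyde | O=Cc1c(OCOC)c(I)c(OCc2ccccc2)cc1OCc1ccccc1 | intermediate
5 | 4,6-bis(benzyloxy)-3-iodo-2-(methoxymethoxy)phenyl formate | O=COc1c(OCOC)c(I)c(OCc2ccccc2)cc1OCc1ccccc1 | intermediate (not isolated)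
6 | 4,6-bis(benzyloxy)-3-iodo-2-(methoxymethoxy)phenol | Oc1c(OCOC)c(I)c(OCc2ccccc2)cc1OCc1ccccc1 | intermediate
7 | 4-fluorobenzaldehyde | O=Cc1ccc(F)cc1 | starting material
8 | 4-[4,6-bis(benzyloxy)-3-iodo-2-(methoxymethoxy)phenoxy]benzaldehyde | O=Cc1ccc(Oc2c(OCOC)c(I)c(OCc3ccccc3)cc2OCc2ccccc2)cc1 | intermediate
9 | 4-[4,6-bis(benzyloxy)-2-hydroxy-3-iodophenoxy]benzaldehyde | O=Cc1ccc(Oc2c(O)c(I)c(OCc3ccccc3)cc2OCc2ccccc2)cc1 | intermediate (key-step precursor)
10 | 4-ethynylanisole | COc1ccc(C#C)cc1 | starting material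
11 | carbon monoxide | [C-]#[O+] | starting material
12 | 4-{4,6-bis(benzyloxy)-2-hydroxy-3-[3-(4-methoxyphenyl)prop-2-ynoyl]phenoxy}benzaldehyde | O=Cc1ccc(Oc2c(O)c(C(=O)C#Cc3ccc(OC)cc3)c(OCc3ccccc3)cc2OCc2ccccc2)cc1 | intermediate (not isolated)
13 | 4-{4,6-bis(benzyloxy)-3-[(2E)-3-(diethylamino)-3-(4-methoxyphenyl)prop-2-enoyl]-2-hydroxyphenoxy}benzaldehyde | O=Cc1ccc(Oc2c(O)c(C(=O)/C=C(/N(CC)CC)c3ccc(OC)cc3)c(OCc3ccccc3)cc2OCc2ccccc2)cc1 | intermediate (not isolated)
14 | 4-{[5,7-bis(benzyloxy)-2-(4-methoxyphenyl)-4-oxo-4H-chromen-8-yl]oxy}benzaldehyde | COc1ccc(-c2cc(=O)c3c(OCc4ccccc4)cc(OCc4ccccc4)c(Oc4ccc(C=O)cc4)c3o2)cc1 | intermediate (key-step product)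
15 | 1-(2,6-dihydroxy-4-methoxyphenyl)ethanone | CC(=O)c1c(O)cc(OC)cc1O | starting material
16 | 5,7-bis(benzyloxy)-8-{4-[(1E)-3-(2,6-dihydroxy-4-methoxyphenyl)-3-oxoprop-1-en-1-yl]phenoxy}-2-(4-methoxyphenyl)-4H-chromen-4-one | COc1ccc(-c2cc(=O)c3c(OCc4ccccc4)cc(OCc4ccccc4)c(Oc4ccc(/C=C/C(=O)c5c(O)cc(OC)cc5O)cc4)c3o2)cc1 | intermediate
17 | 5,7-bis(benzyloxy)-8-[4-(5-hydroxy-7-methoxy-4-oxo-4H-chromen-2-yl)phenoxy]-2-(4-methoxyphenyl)-4H-chromen-4-one | COc1ccc(-c2cc(=O)c3c(OCc4ccccc4)cc(OCc4ccccc4)c(Oc4ccc(-c5cc(=O)c6c(O)cc(OC)cc6o5)cc4)c3o2)cc1 | intermediate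
18 | 5,7-dihydroxy-8-[4-(5-hydroxy-7-methoxy-4-oxo-4H-chromen-2-yl)phenoxy]-2-(4-methoxyphenyl)-4H-chromen-4-one | COc1ccc(-c2cc(=O)c3c(O)cc(O)c(Oc4ccc(-c5cc(=O)c6c(O)cc(OC)cc6o5)cc4)c3o2)cc1 | target

**Step count**

Total: 10 steps. Longest linear sequence: 10 steps (1 to 18); compounds 7, 10, 11 and 15 are bought.

**Steps most likely to fail**

Step 7 (carbonylative annulation). The hindered, electron-rich iodide may add slowly to palladium and lose iodine by reduction. Alkynylation may outrun CO insertion, which leads to a non-carbonylated coupling and furan closure. Et2NH may capture the aroylpalladium species as an amide, or the ynone may close in the 5-exo sense. The fallback sets out from 8 and builds the same ynone without palladium and CO. The aldehyde would be masked as 1,5-bis(benzyloxy)-2-[4-(dimethoxymethyl)phenoxy]-4-iodo-3-(methoxymethoxy)benzene F1 (HC(OMe)3, MeOH, cat. PPTS, rt). Iodine–lithium exchange (n-BuLi, THF, −78 °C) and acylation with N-methoxy-3-(4-methoxyphenyl)-N-methylprop-2-ynamide F2 (made from 10 with n-BuLi and N-methoxy-N-methylcarbamoyl chloride) would give 1-{4,6-bis(benzyloxy)-3-[4-(dimethoxymethyl)phenoxy]-2-(methoxymethoxy)phenyl}-3-(4-methoxyphenyl)prop-2-yn-1-one F3. Aqueous HCl in THF would then free the phenol and the aldehyde to give ynone 12, and Et2NH in EtOH at rt would close it to 14, where the route is rejoined.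

Step 2 (iodination). The electrophile may attack the carbon between the two benzyloxy groups (para to the hydroxyl), or a second iodine may enter. The fallback sets out from 2 and places the iodine by directed metalation. O-Alkylation (NaH, MOMCl, DMF) would give 2,4-bis(benzyloxy)-6-(methoxymethoxy)benzaldehyde F4, and acetalisation (HC(OMe)3, MeOH, cat. PPTS) would give 1,5-bis(benzyloxy)-2-(dimethoxymethyl)-3-(methoxymethoxy)benzene F5. Lithiation directed by the MOM ether to the carbon between the OMOM and benzyloxy groups (n-BuLi, THF, −78 to 0 °C) and an I2 quench would give 1,5-bis(benzyloxy)-2-(dimethoxymethyl)-4-iodo-3-(methoxymethoxy)benzene F6. Mild hydrolysis of the dimethyl acetal alone (PPTS, acetone–H2O, rt) returns to the route at 4.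

Step 8 (Claisen–Schmidt condensation). The doubly deprotonated dihydroxy ketone may enolise too slowly, and prolonged contact with hydroxide may open ring C1 of the flavone by conjugate addition at C2. The fallback sets out from 14 and uses a Baker–Venkataraman sequence with a non-nucleophilic base. Pinnick oxidation (NaClO2, NaH2PO4, 2-methyl-2-butene, t-BuOH–THF–H2O) would give 4-{[5,7-bis(benzyloxy)-2-(4-methoxyphenyl)-4-oxo-4H-chromen-8-yl]oxy}benzoic acid F7. Its acid chloride ((COCl)2, cat. DMF) with excess 15 in pyridine would give 2-acetyl-3-hydroxy-5-methoxyphenyl 4-{[5,7-bis(benzyloxy)-2-(4-methoxyphenyl)-4-oxo-4H-chromen-8-yl]oxy}benzoate F8. O-to-C acyl transfer (LiN(SiMe3)2, THF, −78 to 0 °C) would give 5,7-bis(benzyloxy)-8-{4-[3-(2,6-dihydroxy-4-methoxyphenyl)-3-oxopropanoyl]phenoxy}-2-(4-methoxyphenyl)-4H-chromen-4-one F9. Cyclodehydration (p-TsOH, toluene, 90 °C) returns to the route at 17.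

**Further compounds**

F1 | step 7 | 1,5-bis(benzyloxy)-2-[4-(dimethoxymethyl)phenoxy]-4-iodo-3-(methoxymethoxy)benzene | COC(OC)c1ccc(Oc2c(OCOC)c(I)c(OCc3ccccc3)cc2OCc2ccccc2)cc1
F2 | step 7 | N-methoxy-3-(4-methoxyphenyl)-N-methylprop-2-ynamide | COc1ccc(C#CC(=O)N(C)OC)cc1
F3 | step 7 | 1-{4,6-bis(benzyloxy)-3-[4-(dimethoxymethyl)phenoxy]-2-(methoxymethoxy)phenyl}-3-(4-methoxyphenyl)prop-2-yn-1-one | COC(OC)c1ccc(Oc2c(OCOC)c(C(=O)C#Cc3ccc(OC)cc3)c(OCc3ccccc3)cc2OCc2ccccc2)cc1
F4 | step 2 | 2,4-bis(benzyloxy)-6-(methoxymethoxy)benzaldehyde | COCOc1cc(OCc2ccccc2)cc(OCc2ccccc2)c1C=O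
F5 | step 2 | 1,5-bis(benzyloxy)-2-(dimethoxymethyl)-3-(methoxymethoxy)benzene | COCOc1cc(OCc2ccccc2)cc(OCc2ccccc2)c1C(OC)OC
F6 | step 2 | 1,5-bis(benzyloxy)-2-(dimethoxymethyl)-4-iodo-3-(methoxymethoxy)benzene | COCOc1c(I)c(OCc2ccccc2)cc(OCc2ccccc2)c1C(OC)OC
F7 | step 8 | 4-{[5,7-bis(benzyloxy)-2-(4-methoxyphenyl)-4-oxo-4H-chromen-8-yl]oxy}benzoic acid | COc1ccc(-c2cc(=O)c3c(OCc4ccccc4)cc(OCc4ccccc4)c(Oc4ccc(C(=O)O)cc4)c3o2)cc1
F8 | step 8 | 2-acetyl-3-hydroxy-5-methoxyphenyl 4-{[5,7-bis(benzyloxy)-2-(4-methoxyphenyl)-4-oxo-4H-chromen-8-yl]oxy}benzoate | COc1ccc(-c2cc(=O)c3c(OCc4ccccc4)cc(OCc4ccccc4)c(Oc4ccc(C(=O)Oc5cc(OC)cc(O)c5C(C)=O)cc4)c3o2)cc1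
F9 | step 8 | 5,7-bis(benzyloxy)-8-{4-[3-(2,6-dihydroxy-4-methoxyphenyl)-3-oxopropanoyl]phenoxy}-2-(4-methoxyphenyl)-4H-chromen-4-one | COc1ccc(-c2cc(=O)c3c(OCc4ccccc4)cc(OCc4ccccc4)c(Oc4ccc(C(=O)CC(=O)c5c(O)cc(OC)cc5O)cc4)c3o2)cc1
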